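**Retrosynthetic overview**

- Feature: C20 (the OCH2 on C10) and C17 (the methyl on C8) are 1,3-diaxial on the β face of ring B, so a CH2 tied to O20 through silicon can reach C8 of a C8=C14–C13=O enone only from the face the methyl must occupy.
- Endgame: hydroquinone ⇐ dimethyl ether; C19→O20 δ-lactone ⇐ 19,20-diol; C17–H ⇐ C17–Si; C13 carbinol ⇐ ketone via methylidene and α-epoxide; C14–C15 ⇐ enolate benzylation; C8–C17 ⇐ silicon-tethered radical conjugate addition.
- Precursor: ring C enone ⇐ Birch reduction of a 13-methoxy arene; C4 methyl ⇐ α-face ester enolate methylation in the tricycle; ring B (C9–C10) ⇐ spiro-epoxide/arene cyclialkylation; C5 ⇐ anti conjugate addition to a silyloxy enoate whose carbinol comes from a CBS reduction.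
- Ring order: ring A (purchased) → aryl ring C attached through C6–C7 → ring B closed → ring C dearomatised → temporary oxasilepane (key step) → δ-lactone last.

Key step: step 14

Remark: diterpene numbering is used (C4 bears C18 α and C19 β, C10 bears C20 β, C8 bears C17 β, C15 is the benzylic carbon on C14; β is the face of C17 and C20). The (R)-oxazaborolidine is assumed to give the (S)-carbinol, with the alkenyl arm of the enone acting as the large group.

**Route**

Step 1
Reactants: 1 methyl 3-oxocyclohex-1-ene-1-carboxylate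
Product: 2 methyl (S)-3-hydroxycyclohex-1-ene-1-carboxylate
Conditions: (R)-2-methyl-CBS-oxazaborolidine (10 mol %), BH3·SMe2, THF, −20 °C; MeOH, aqueous work-up
Reagents that add atoms: none
Why: Corey–Bakshi–Shibata reduction, in which the oxazaborolidine–borane complex delivers hydride to one face of the ketone and so sets the C10 carbinol as (S), while the conjugated ester is not reduced at this temperature.

Step 2
Reactants: 2 methyl (S)-3-hydroxycyclohex-1-ene-1-carboxylate
Product: 3 methyl (S)-3-[(tert-butyldimethylsilyl)oxy]cyclohex-1-ene-1-carboxylate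
Conditions: TBSCl, imidazole, DMF, rt
Reagents that add atoms: tert-butyldimethylsilyl chloride, CC(C)(C)[Si](C)(C)Cl
Why: Standard silylation of a secondary allylic alcohol, which installs the bulky group that directs the next addition to the opposite face.

Step 3
Reactants: 3 methyl (S)-3-[(tert-butyldimethylsilyl)oxy]cyclohex-1-ene-1-carboxylate; 4 1-(2-bromoethyl)-3-methoxybenzene
Product: 7 methyl (1R,2S,3S)-3-[(tert-butyldimethylsilyl)oxy]-2-[2-(3-methoxyphenyl)ethyl]cyclohexane-1-carboxylate, via Grignard reagent 5 (not isolated), via silyl ketene acetal 6 (not isolated)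
Conditions: 4, Mg, THF, rt; then 3, CuBr·SMe2 (10 mol %), TMSCl, DMPU, THF, −78 → −30 °C; then NaOMe (cat.), MeOH, 50 °C
Reagents that add atoms: none
Why: Copper-catalysed, TMSCl-accelerated conjugate addition of a Grignard reagent to an enoate, in which the nucleophile should enter C5 anti to the pseudoaxial C10 silyloxy group and so fix C5, after which methoxide equilibration should place the C4 ester equatorial (all-trans) and any residual C4 epimer is removable by chromatography.

Step 4
Reactants: 7 all-trans silyloxy ester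
Product: 8 methyl (1R,2S,3S)-3-hydroxy-2-[2-(3-methoxyphenyl)ethyl]cyclohexane-1-carboxylate
Conditions: HCl (cat., from AcCl), MeOH, rt
Reagents that add atoms: none
Why: Acid-catalysed methanolysis of the secondary TBS ether, in which methanol as solvent keeps the methyl ester open and neither C4 nor C5 is touched.

Step 5
Reactants: 8 hydroxy ester
Product: 9 methyl (1R,2S)-2-[2-(3-methoxyphenyl)ethyl]-3-oxocyclohexane-1-carboxylate
Conditions: Dess–Martin periodinane, CH2Cl2, rt
Reagents that add atoms: none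
Why: Dess–Martin oxidation under non-enolising conditions keeps C5, and because the trans-diequatorial keto ester is the stable diastereomer a later equilibration at C5 would return to it.

Step 6
Reactants: 9 trans keto ester
Product: 10 methyl (3R,4S,5R)-4-[2-(3-methoxyphenyl)ethyl]-1-oxaspiro[2.5]octane-5-carboxylate
Conditions: Me3S(O)I, NaH, DMSO, rt
Reagents that add atoms: trimethylsulfoxonium iodide, C[S+](C)(C)=O.[I-]
Why: Corey–Chaykovsky epoxidation, in which the sulfoxonium ylide adds reversibly and closes from the equatorial C–C betaine, so the new CH2 should be equatorial and the oxygen axial on the β face of C10.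

Step 7
Reactants: 10 spiro-epoxide
Product: 11 methyl 20-hydroxy-13-methoxy-19-norpodocarpa-8,11,13-trien-18-oate (trans-fused; CO2Me equatorial on C4; H-5 α; CH2OH on C10 β)
Conditions: BF3·OEt2 (0.3 equiv), CH2Cl2, −78 °C
Reagents that add atoms: none
Why: Epoxide-initiated Friedel–Crafts cyclialkylation (6-exo attack at the tertiary epoxide carbon), in which the arene carbon para to OMe should displace the axial C10–O bond from the opposite side, so that C9 becomes equatorial and C20 axial β, trans to H-5.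

Step 8
Reactants: 11 tricyclic hydroxy ester
Product: 12 20-O-benzyl ether of 11
Conditions: NaH, BnBr, Bu4NI (cat.), THF/DMF, 0 °C
Reagents that add atoms: benzyl bromide, BrCc1ccccc1
Why: Williamson etherification of the primary neopentyl alcohol, which masks O20 through the enolate chemistry with a group that the later dissolving-metal step removes.

Step 9
Reactants: 12 benzyl ether ester
Product: 14 methyl 20-(benzyloxy)-13-methoxypodocarpa-8,11,13-trien-19-oate (4α-methyl; 4β-axial ester), via lithium ester enolate 13 (not isolated)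
Conditions: LDA, THF/DMPU, −78 → 0 °C; then MeI, −78 → 0 °C
Reagents that add atoms: iodomethane, CI
Why: Alkylation of the exocyclic ester enolate, in which the axial C20 benzyloxymethyl group on C10 blocks the β face, so MeI should enter from the α face and give the equatorial C18 methyl and the axial C19 ester.

Step 10
Reactants: 14 quaternary ester
Product: 15 20-(benzyloxy)-13-methoxypodocarpa-8,11,13-trien-19-ol
Conditions: LiAlH4, THF, 0 °C → reflux
Reagents that add atoms: none
Why: Hydride reduction of the hindered axial ester to the primary C19 alcohol, with no stereocentre affected.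

Step 11
Reactants: 15 C19 alcohol
Product: 16 19-O-triisopropylsilyl ether of 15
Conditions: TIPSOTf, 2,6-lutidine, CH2Cl2, 0 °C
Reagents that add atoms: triisopropylsilyl triflate, CC(C)[Si](C(C)C)(C(C)C)OS(=O)(=O)C(F)(F)F
Why: Silylation with the reactive triflate gives O19 a group stable to Li/NH3, acid, base and radicals while O20 carries one that the Birch step removes, so the two oxygens are told apart without any selective reaction.

Step 12
Reactants: 16 bis-protected 13-methoxy arene
Product: 18 20-hydroxy-19-[(triisopropylsilyl)oxy]podocarp-8-en-13-one (β,γ-enone with C8=C9), via dienol ether 17 (not isolated)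
Conditions: Li, NH3(l), THF, t-BuOH, −78 → −33 °C; NH4Cl; then (CO2H)2 (cat.), THF/MeOH/H2O, rt
Reagents that add atoms: water, O
Why: Birch reduction gives the 1-methoxycyclohexa-1,4-diene (C12=C13 and C8=C9) and cleaves the benzyl ether in the same pot, and mild oxalic acid hydrolysis of the enol ether should stop at the β,γ-unsaturated ketone, which is no Michael acceptor for the free C20 hydroxyl.

Step 13
Reactants: 18 β,γ-enone alcohol; 19 (bromomethyl)chlorodimethylsilane
Product: 21 20-{[(bromomethyl)dimethylsilyl]oxy}-19-[(triisopropylsilyl)oxy]-9α-podocarp-8(14)-en-13-one, via silylated β,γ-enone 20 (not isolated)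
Conditions: 19, Et3N, DMAP (cat.), CH2Cl2, 0 °C; then DBU (0.2 equiv), 0 °C → rt
Reagents that add atoms: none
Why: Silylation of the C20 alcohol followed by base-mediated isomerisation through the dienolate (γ-protonation at C9) to the conjugated C8=C14 enone, in which reversible protonation should set H-9 α (anti to C20) and masking O20 before the enone appears prevents oxa-Michael closure onto C8.

Step 14
Reactants: 21 enone (bromomethyl)dimethylsilyl ether
Product: 22 13-ketone in which C17 on C8β is joined to O20 through SiMe2 (2,2-dimethyl-1,2-oxasilepane over C8–C9–C10; H-9 α; 19-OTIPS)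
Conditions: Bu3SnH (1.3 equiv, syringe pump), AIBN (cat.), benzene, 80 °C, 0.005 M
Reagents that add atoms: none
Why: Bu3Sn• abstracts bromine to give a nucleophilic α-silylmethyl radical that adds to C8, the β-carbon of the C8=C14–C13=O enone, and the resulting C14 α-keto radical takes hydrogen from Bu3SnH to carry the chain. The closest known reaction type is the silicon-tethered radical cyclisation of (bromomethyl)dimethylsilyl ethers of allylic and homoallylic alcohols used for angular methylation, here extended by one atom to a bishomoallylic silyl ether. The one new ring, the seven-membered oxasilepane, closes 7-exo-trig at C8, whereas the 8-endo alternative at C14 is polarity-mismatched and would leave an unstabilised radical. The new quaternary stereocentre C8 is controlled by the tether: C20 is axial on the β face of C10 and 1,3-diaxial to the β lobe of the C8 p orbital, so C17 can only arrive on the β face and the trans-anti C8/C9/C10 array should result. The step needs facial selectivity at C8 and ring closure faster than direct reduction of the radical; the first is secured by the anchor on C20, the second by the polarity match, the long Si–O and Si–C bonds and slow addition of the stannane at high dilution.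

Step 15
Reactants: 22 tethered 13-ketone
Product: 24 C11=C12 enone of 22, via trimethylsilyl enol ether 23 (not isolated)
Conditions: LDA, TMSCl, THF, −78 °C; solvent exchange; Pd(OAc)2 (1.1 equiv), MeCN, rt
Reagents that add atoms: none
Why: Kinetic enolisation away from the neopentyl C14 followed by Saegusa–Ito oxidation, in which only C11=C12 can form because C8 is quaternary, so the enone leaves C14 as the single enolisable position of the C13 ketone.

Step 16
Reactants: 24 C11=C12 enone; 25 2-(bromomethyl)-1,4-dimethoxybenzene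
Product: 27 14α-(2,5-dimethoxybenzyl) enone (H-14 β), via lithium dienolate 26 (not isolated)
Conditions: LDA, THF, −78 °C; then 25, DMPU, −78 → −20 °C
Reagents that add atoms: none
Why: α′-Deprotonation of the enone gives the cross-conjugated dienolate, which should be alkylated at C14 from the α face, anti to the axial C8–CH2Si bond (axial enolate alkylation), so the benzyl group is 14α.

Step 17
Reactants: 27 benzylated enone
Product: 28 14α-(2,5-dimethoxybenzyl) saturated 13-ketone
Conditions: H2 (1 atm), Pd/C, EtOAc, rt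
Reagents that add atoms: none
Why: Heterogeneous hydrogenation of the disubstituted enone C=C under neutral conditions, which creates no stereocentre and leaves C14, the siloxane and the aryl ethers untouched.

Step 18
Reactants: 28 saturated ketone
Product: 29 13-methylidene compound
Conditions: Cp2TiMe2, toluene, 70 °C, dark
Reagents that add atoms: dimethyltitanocene Cp2TiMe2, C[Ti](C)(C1C=CC=C1)C1C=CC=C1
Why: Petasis methylenation through Cp2Ti=CH2, chosen because the reagent is not basic and the epimerisable C14 centre next to the hindered ketone should be kept.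

Step 19
Reactants: 29 exocyclic alkene
Product: 30 13α,16-epoxide (oxygen on the α face; CH2 β)
Conditions: dimethyldioxirane, acetone, 0 °C
Reagents that add atoms: dimethyldioxirane, CC1(C)OO1
Why: Neutral dioxirane epoxidation of the 1,1-disubstituted alkene, in which the β (axial) face of C13 is shielded by the 1,3-diaxial C8–CH2Si group, so oxygen should be delivered from the α (equatorial) direction.

Step 20
Reactants: 30 spiro-epoxide
Product: 31 13α-hydroxy-13β-methyl compound (silicon tether and TIPS ether intact)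
Conditions: LiBHEt3, THF, 0 °C → rt
Reagents that add atoms: none
Why: SN2 hydride opening of the epoxide at its primary carbon turns the β-CH2 into the C16 methyl and leaves the α-oxygen as the tertiary C13 alcohol, so C13 keeps the configuration of the epoxide.

Step 21
Reactants: 31 tertiary alcohol
Product: 32 triol (C17 methyl on C8β; C19-OH; C20-OH; 13α-OH; 14α-(2,5-dimethoxybenzyl))
Conditions: Bu4NF·3H2O (excess), DMF, 80 °C
Reagents that add atoms: none
Why: Fluoride-promoted protodesilylation of the cyclic siloxane (pentacoordinate silicate, protonolysis of the C17–Si bond, helped by the nearby O20 alkoxide) reveals the C17 methyl and the C20 alcohol, and the same reagent removes the TIPS ether from O19.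

Step 22
Reactants: 32 triol
Product: 34 19→20 δ-lactone bis(methyl ether), via lactol 33 (not isolated)
Conditions: TEMPO (cat.), PhI(OAc)2 (2.2 equiv), CH2Cl2, rt
Reagents that add atoms: none
Why: Oxoammonium oxidation of a 1,5-diol to the δ-lactone, in which the C19 alcohol (one syn-axial neighbour) should react before the C20 alcohol (flanked by C17 and C19), so the aldehyde forms at C19, is trapped by O20 as the lactol and is oxidised to the C19 carbonyl, the tertiary alcohol being inert.

Step 23
Reactants: 34 lactone bis(methyl ether)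
Product: 36 target CNP0148621.1, via benzoquinone 35 (not isolated)
Conditions: Ce(NH4)2(NO3)6, MeCN/H2O, 0 °C; then Na2S2O4 (aq), rt
Reagents that add atoms: water, O
Why: Oxidative demethylation of the 1,4-dimethoxyarene to the benzoquinone by tetravalent cerium followed by dithionite reduction to the hydroquinone, conditions under which the lactone and the tertiary alcohol are stable.

**Compound list**

1 | methyl 3-oxocyclohex-1-ene-1-carboxylate | COC(=O)C1=CC(=O)CCC1 | starting material
2 | methyl (S)-3-hydroxycyclohex-1-ene-1-carboxylate | COC(=O)C1=C[C@@H](O)CCC1 | intermediate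
3 | methyl (S)-3-[(tert-butyldimethylsilyl)oxy]cyclohex-1-ene-1-carboxylate | COC(=O)C1=C[C@@H](O[Si](C)(C)C(C)(C)C)CCC1 | intermediate
4 | 1-(2-bromoethyl)-3-methoxybenzene | COc1cccc(CCBr)c1 | starting material
5 | 2-(3-methoxyphenyl)ethylmagnesium bromide (formed in situ) | COc1cccc(CC[Mg]Br)c1 | intermediate
6 | trimethylsilyl ketene acetal of 7 (C4=C19; formed in situ) | COc1cccc(CC[C@@H]2[C@@H](O[Si](C)(C)C(C)(C)C)CCCC2=C(OC)O[Si](C)(C)C)c1 | intermediate
7 | methyl (1R,2S,3S)-3-[(tert-butyldimethylsilyl)oxy]-2-[2-(3-methoxyphenyl)ethyl]cyclohexane-1-carboxylate | COc1cccc(CC[C@@H]2[C@@H](O[Si](C)(C)C(C)(C)C)CCC[C@H]2C(=O)OC)c1 | intermediate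
8 | methyl (1R,2S,3S)-3-hydroxy-2-[2-(3-methoxyphenyl)ethyl]cyclohexane-1-carboxylate | COc1cccc(CC[C@@H]2[C@@H](O)CCC[C@H]2C(=O)OC)c1 | intermediate
9 | methyl (1R,2S)-2-[2-(3-methoxyphenyl)ethyl]-3-oxocyclohexane-1-carboxylate | COc1cccc(CC[C@@H]2C(=O)CCC[C@H]2C(=O)OC)c1 | intermediate
10 | methyl (3R,4S,5R)-4-[2-(3-methoxyphenyl)ethyl]-1-oxaspiro[2.5]octane-5-carboxylate (epoxide oxygen axial) | COc1cccc(CC[C@@H]2[C@@]3(CO3)CCC[C@H]2C(=O)OC)c1 | intermediate
11 | methyl 20-hydroxy-13-methoxy-19-norpodocarpa-8,11,13-trien-18-oate (trans-fused; 4α-CO2Me equatorial; H-5 α; 10β-CH2OH) | COc1ccc2c(c1)CC[C@@H]1[C@]2(CO)CCC[C@H]1C(=O)OC | intermediate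
12 | 20-O-benzyl ether of 11 | COc1ccc2c(c1)CC[C@@H]1[C@]2(COCc2ccccc2)CCC[C@H]1C(=O)OC | intermediate
13 | lithium ester enolate of 12 (C4=C(OMe)OLi; formed in situ) | COc1ccc2c(c1)CC[C@@H]1[C@]2(COCc2ccccc2)CCCC1=C(OC)O[Li] | intermediate
14 | methyl 20-(benzyloxy)-13-methoxypodocarpa-8,11,13-trien-19-oate (4α-methyl; 4β-axial CO2Me) | COc1ccc2c(c1)CC[C@@H]1[C@]2(COCc2ccccc2)CCC[C@]1(C)C(=O)OC | intermediate
15 | 20-(benzyloxy)-13-methoxypodocarpa-8,11,13-trien-19-ol | COc1ccc2c(c1)CC[C@@H]1[C@]2(COCc2ccccc2)CCC[C@]1(C)CO | intermediate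
16 | 20-(benzyloxy)-13-methoxy-19-[(triisopropylsilyl)oxy]podocarpa-8,11,13-triene | COc1ccc2c(c1)CC[C@@H]1[C@]2(COCc2ccccc2)CCC[C@]1(C)CO[Si](C(C)C)(C(C)C)C(C)C | intermediate
17 | 13-methoxy-19-[(triisopropylsilyl)oxy]podocarpa-8,12-dien-20-ol (formed in situ) | COC1=CCC2=C(C1)CC[C@@H]1[C@]2(CO)CCC[C@]1(C)CO[Si](C(C)C)(C(C)C)C(C)C | intermediate
18 | 20-hydroxy-19-[(triisopropylsilyl)oxy]podocarp-8-en-13-one (β,γ-enone; C8=C9) | O=C1CCC2=C(C1)CC[C@@H]1[C@]2(CO)CCC[C@]1(C)CO[Si](C(C)C)(C(C)C)C(C)C | intermediate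
19 | (bromomethyl)chlorodimethylsilane | C[Si](C)(Cl)CBr | starting material
20 | 20-O-[(bromomethyl)dimethylsilyl] ether of 18 (formed in situ) | O=C1CCC2=C(C1)CC[C@@H]1[C@]2(CO[Si](C)(C)CBr)CCC[C@]1(C)CO[Si](C(C)C)(C(C)C)C(C)C | intermediate
21 | 20-{[(bromomethyl)dimethylsilyl]oxy}-19-[(triisopropylsilyl)oxy]-9α-podocarp-8(14)-en-13-one | O=C1C=C2CC[C@@H]3[C@](CO[Si](C)(C)CBr)(CCC[C@]3(C)CO[Si](C(C)C)(C(C)C)C(C)C)[C@H]2CC1 | intermediate
22 | 13-ketone with C17 on C8β joined to O20 through SiMe2 (2,2-dimethyl-1,2-oxasilepane over C8–C9–C10; H-9 α; 19-OTIPS) | C1[C@@]23CC[C@@H]4[C@](CO[Si]1(C)C)(CCC[C@]4(C)CO[Si](C(C)C)(C(C)C)C(C)C)[C@H]2CCC(=O)C3 | intermediate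
23 | 13-O-trimethylsilyl C12=C13 enol ether of 22 (formed in situ) | C1[C@@]23CC[C@@H]4[C@](CO[Si]1(C)C)(CCC[C@]4(C)CO[Si](C(C)C)(C(C)C)C(C)C)[C@H]2CC=C(O[Si](C)(C)C)C3 | intermediate
24 | C11=C12 enone of 22 | C1[C@@]23CC[C@@H]4[C@](CO[Si]1(C)C)(CCC[C@]4(C)CO[Si](C(C)C)(C(C)C)C(C)C)[C@H]2C=CC(=O)C3 | intermediate
25 | 2-(bromomethyl)-1,4-dimethoxybenzene | COc1ccc(OC)c(CBr)c1 | starting material
26 | lithium dienolate of 24 (C11=C12–C13(OLi)=C14; formed in situ) | C1[C@@]23CC[C@@H]4[C@](CO[Si]1(C)C)(CCC[C@]4(C)CO[Si](C(C)C)(C(C)C)C(C)C)[C@H]2C=CC(O[Li])=C3 | intermediate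
27 | 14α-(2,5-dimethoxybenzyl) derivative of enone 24 (H-14 β) | C1[C@@]23CC[C@@H]4[C@](CO[Si]1(C)C)(CCC[C@]4(C)CO[Si](C(C)C)(C(C)C)C(C)C)[C@H]2C=CC(=O)[C@@H]3Cc1cc(OC)ccc1OC | intermediate
28 | 14α-(2,5-dimethoxybenzyl) saturated 13-ketone | C1[C@@]23CC[C@@H]4[C@](CO[Si]1(C)C)(CCC[C@]4(C)CO[Si](C(C)C)(C(C)C)C(C)C)[C@H]2CCC(=O)[C@@H]3Cc1cc(OC)ccc1OC | intermediate
29 | 13-methylidene compound | C1[C@@]23CC[C@@H]4[C@](CO[Si]1(C)C)(CCC[C@]4(C)CO[Si](C(C)C)(C(C)C)C(C)C)[C@H]2CCC(=C)[C@@H]3Cc1cc(OC)ccc1OC | intermediate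
30 | 13α,16-epoxide (oxygen α; CH2 β) | C1[C@@]23CC[C@@H]4[C@](CO[Si]1(C)C)(CCC[C@]4(C)CO[Si](C(C)C)(C(C)C)C(C)C)[C@H]2CC[C@@]5(CO5)[C@@H]3Cc1cc(OC)ccc1OC | intermediate
31 | 13α-hydroxy-13β-methyl compound (silicon tether and TIPS ether intact) | C1[C@@]23CC[C@@H]4[C@](CO[Si]1(C)C)(CCC[C@]4(C)CO[Si](C(C)C)(C(C)C)C(C)C)[C@H]2CC[C@](C)(O)[C@@H]3Cc1cc(OC)ccc1OC | intermediate
32 | triol (8β-methyl; C19-OH; C20-OH; 13α-OH; 14α-(2,5-dimethoxybenzyl)) | C[C@@]12CC[C@@H]3[C@](CO)(CCC[C@]3(C)CO)[C@H]1CC[C@](C)(O)[C@@H]2Cc1cc(OC)ccc1OC | intermediate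
33 | lactol (C19 hemiacetal closed by O20; formed in situ) | C[C@@]12CC[C@@H]3[C@]4(CCC[C@]3(C)C(O)OC4)[C@H]1CC[C@](C)(O)[C@@H]2Cc1cc(OC)ccc1OC | intermediate
34 | 19→20 δ-lactone bis(methyl ether) of the target | C[C@@]12CC[C@@H]3[C@]4(CCC[C@]3(C)C(=O)OC4)[C@H]1CC[C@](C)(O)[C@@H]2Cc1cc(OC)ccc1OC | intermediate
35 | 2-substituted 1,4-benzoquinone of the target (formed in situ) | C[C@@]12CC[C@@H]3[C@]4(CCC[C@]3(C)C(=O)OC4)[C@H]1CC[C@](C)(O)[C@@H]2CC1=CC(=O)C=CC1=O | intermediate
36 | CNP0148621.1 | C[C@@]12CC[C@@H]3[C@]4(CCC[C@]3(C)C(=O)OC4)[C@H]1CC[C@](C)(O)[C@@H]2Cc1cc(O)ccc1O | target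

**Step count and risks**

Total step count: 23. Longest linear sequence: 23 steps (1 → 36); compounds 4, 19 and 25 enter as purchased reagents.

Steps most likely to fail:

1. Step 14. The α-silylmethyl radical may be reduced by the stannane, or may translocate by hydrogen abstraction, before it closes the seven-membered ring, leaving C8 unmethylated. Fallback (hydroxyl-directed cyclopropanation and reductive ring opening) sets out from 18 and returns at 32. TBSCl/imidazole and then DBU should give the conjugated 20-O-TBS enone F1. LiBH(s-Bu)3 should attack equatorially to give the pseudoaxial 13β-allylic alcohol F2. Et2Zn/CH2I2 should then deliver CH2 syn to that hydroxyl to give the 8β,14β-methano carbinol F3, and Dess–Martin oxidation gives the cyclopropyl ketone F4. Li/NH3 should cleave the external C14–C17 bond to reveal the C8β methyl and a C13–C14 enolate, which is trapped with 25 to give the 14α-benzyl 8β-methyl ketone F5. Cp2TiMe2 gives the methylidene compound F6, dimethyldioxirane the α-epoxide F7, and LiBHEt3 the tertiary alcohol F8; Bu4NF then removes both silyl ethers to give 32.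

2. Step 7. Ionisation of the activated epoxide may outrun capture by the arene, leading to a 1,2-hydride shift to the aldehyde (Meinwald rearrangement) or to loss of the inversion pathway and erosion of the trans ring fusion. Fallback (arene–olefin cyclisation without an epoxide) sets out from 9 and returns at 11. Cp2TiMe2 should give the methylidene ester F9. Hg(OTf)2·PhNMe2 in MeNO2, followed by aqueous NaCl, should close ring B through the bridged mercurinium ion to the C20 chloromercurio tricycle F10. Oxidative demercuration (NaBH4, O2, DMF) then gives 11.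

3. Step 22. Site discrimination between the two neopentyl primary alcohols may be insufficient; first oxidation at C20 would lead to the regioisomeric lactone. Fallback (differentiation by protecting groups) sets out from 31 and returns at 34. KOtBu in wet DMSO should protodesilylate the tether but keep the TIPS ether, giving the C20 alcohol F11. Ac2O/DMAP/pyridine gives the C20 acetate F12, HF·pyridine the C19 alcohol F13, and TEMPO/PhI(OAc)2 in MeCN/H2O the C19 carboxylic acid F14. K2CO3/MeOH followed by dilute HCl removes the acetate and closes the lactone to 34.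

**Further compounds**

F1 | step 14 | 20-[(tert-butyldimethylsilyl)oxy]-19-[(triisopropylsilyl)oxy]-9α-podocarp-8(14)-en-13-one | O=C1C=C2CC[C@@H]3[C@](CO[Si](C)(C)C(C)(C)C)(CCC[C@]3(C)CO[Si](C(C)C)(C(C)C)C(C)C)[C@H]2CC1
F2 | step 14 | 13β-allylic alcohol of F1 | O[C@H]1C=C2CC[C@@H]3[C@](CO[Si](C)(C)C(C)(C)C)(CCC[C@]3(C)CO[Si](C(C)C)(C(C)C)C(C)C)[C@H]2CC1
F3 | step 14 | 8β,14β-methano 13β-carbinol | O[C@H]1[C@H]2C[C@]23CC[C@@H]4[C@](CO[Si](C)(C)C(C)(C)C)(CCC[C@]4(C)CO[Si](C(C)C)(C(C)C)C(C)C)[C@H]3CC1
F4 | step 14 | 8β,14β-methano 13-ketone | O=C1[C@H]2C[C@]23CC[C@@H]4[C@](CO[Si](C)(C)C(C)(C)C)(CCC[C@]4(C)CO[Si](C(C)C)(C(C)C)C(C)C)[C@H]3CC1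
F5 | step 14 | 14α-(2,5-dimethoxybenzyl)-8β-methyl 13-ketone (20-OTBS; 19-OTIPS) | C[C@@]12CC[C@@H]3[C@](CO[Si](C)(C)C(C)(C)C)(CCC[C@]3(C)CO[Si](C(C)C)(C(C)C)C(C)C)[C@H]1CCC(=O)[C@@H]2Cc1cc(OC)ccc1OC
F6 | step 14 | 13-methylidene compound from F5 | C[C@@]12CC[C@@H]3[C@](CO[Si](C)(C)C(C)(C)C)(CCC[C@]3(C)CO[Si](C(C)C)(C(C)C)C(C)C)[C@H]1CCC(=C)[C@@H]2Cc1cc(OC)ccc1OC
F7 | step 14 | 13α,16-epoxide from F6 | C[C@@]12CC[C@@H]3[C@](CO[Si](C)(C)C(C)(C)C)(CCC[C@]3(C)CO[Si](C(C)C)(C(C)C)C(C)C)[C@H]1CC[C@@]3(CO3)[C@@H]2Cc1cc(OC)ccc1OC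
F8 | step 14 | 13α-hydroxy-13β-methyl bis(silyl ether) | C[C@@]12CC[C@@H]3[C@](CO[Si](C)(C)C(C)(C)C)(CCC[C@]3(C)CO[Si](C(C)C)(C(C)C)C(C)C)[C@H]1CC[C@](C)(O)[C@@H]2Cc1cc(OC)ccc1OC
F9 | step 7 | methyl (1R,2S)-2-[2-(3-methoxyphenyl)ethyl]-3-methylidenecyclohexane-1-carboxylate | COc1cccc(CC[C@@H]2C(=C)CCC[C@H]2C(=O)OC)c1
F10 | step 7 | C20 chloromercurio analogue of 11 | COc1ccc2c(c1)CC[C@@H]1[C@]2(C[Hg]Cl)CCC[C@H]1C(=O)OC
F11 | step 22 | C20 alcohol with C17 methyl and 19-OTIPS retained | C[C@@]12CC[C@@H]3[C@](CO)(CCC[C@]3(C)CO[Si](C(C)C)(C(C)C)C(C)C)[C@H]1CC[C@](C)(O)[C@@H]2Cc1cc(OC)ccc1OC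
F12 | step 22 | C20 acetate of F11 | C[C@@]12CC[C@@H]3[C@](COC(C)=O)(CCC[C@]3(C)CO[Si](C(C)C)(C(C)C)C(C)C)[C@H]1CC[C@](C)(O)[C@@H]2Cc1cc(OC)ccc1OC
F13 | step 22 | C19 alcohol C20 acetate | C[C@@]12CC[C@@H]3[C@](COC(C)=O)(CCC[C@]3(C)CO)[C@H]1CC[C@](C)(O)[C@@H]2Cc1cc(OC)ccc1OC
F14 | step 22 | C19 carboxylic acid C20 acetate | C[C@@]12CC[C@@H]3[C@](COC(C)=O)(CCC[C@]3(C)C(=O)O)[C@H]1CC[C@](C)(O)[C@@H]2Cc1cc(OC)ccc1OC
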